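The C10 methyl (C20) of the cyclohexane ring is cis to the side-chain carbon C6 on the neighbouring ring carbon C5. C20 is therefore disconnected to a ring C1=C10 alkene and delivered from a hydroxyl on C6. In one operation a hydroxyl-directed zinc-carbenoid cyclopropanation forms C10–C20 and C1–C20, closes a cis-fused cyclopropane and fixes the quaternary centre C10 relative to C5; hydrogenolysis of C1–C20 later unveils the methyl. The precursor is the (R)-homoallylic alcohol [2-(silyloxymethyl)-6,6-dimethylcyclohex-2-en-1-yl]methanol, with the C9 oxygen carried as a non-migrating triisopropylsilyl (TIPS) ether, made by CBS reduction and a Still–Wittig [2,3] shift.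

Key step: step 6

Numbering used: ring C1–C5 and C10; C20 = methyl on C10; C6–C7–C8(=O)–C17 = oxobutyl chain on C5; C9 = ketone carbon on C10; C11–C15 = chain to the ester carbon, with the C13 methyl.

Assumption: the senses of induction in steps 3 and 14 are assigned from the accepted models for these catalysts; should either prove opposite, the enantiomeric CBS catalyst or the pseudoenantiomeric (DHQ)2AQN is used instead.

Step 1
Reactants: 1 4,4-dimethylcyclohex-2-en-1-one
Product: 2 2-(hydroxymethyl)-4,4-dimethylcyclohex-2-en-1-one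
Conditions: 37% aq. HCHO, DMAP (cat.), THF/H2O, rt
Reagents that add atoms: formaldehyde, C=O
Why: Morita–Baylis–Hillman α-hydroxymethylation, in which DMAP adds reversibly to the β-carbon, the resulting enolate adds to formaldehyde and loss of DMAP restores the enone; no stereocentre is formed.

Step 2
Reactants: 2 2-(hydroxymethyl)-4,4-dimethylcyclohex-2-en-1-one
Product: 3 4,4-dimethyl-2-({[tri(propan-2-yl)silyl]oxy}methyl)cyclohex-2-en-1-one
Conditions: TIPSCl, imidazole, DMF, rt
Reagents that add atoms: chlorotri(propan-2-yl)silane, CC(C)[Si](Cl)(C(C)C)C(C)C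
Why: Standard silylation of a primary alcohol; the bulky TIPS group is chosen because it should not migrate to a neighbouring alkoxide in steps 4 and 5, binds zinc poorly in step 6 and survives acetic acid in step 7.

Step 3
Reactants: 3 4,4-dimethyl-2-({[tri(propan-2-yl)silyl]oxy}methyl)cyclohex-2-en-1-one
Product: 4 (1S)-4,4-dimethyl-2-({[tri(propan-2-yl)silyl]oxy}methyl)cyclohex-2-en-1-ol
Conditions: (R)-1-methyl-3,3-diphenyltetrahydro-1H,3H-pyrrolo[1,2-c][1,3,2]oxazaborole ((R)-Me-CBS, 10 mol%), BH3·SMe2, THF, −20 °C; MeOH, then H2O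
Reagents that add atoms: none
Why: Corey–Bakshi–Shibata 1,2-reduction in which the α-branched alkenyl carbon acts as the large group and the ring CH2 as the small group, so the catalyst-bound borane should deliver hydride to the face that gives the (S)-carbinol at C1.

Step 4
Reactants: 4 (1S)-4,4-dimethyl-2-({[tri(propan-2-yl)silyl]oxy}methyl)cyclohex-2-en-1-ol
Product: 5 tributyl({[(1S)-4,4-dimethyl-2-({[tri(propan-2-yl)silyl]oxy}methyl)cyclohex-2-en-1-yl]oxy}methyl)stannane
Conditions: KH, Bu3SnCH2I, THF, 0 °C → rt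
Reagents that add atoms: tributyl(iodomethyl)stannane, CCCC[Sn](CCCC)(CCCC)CI
Why: Williamson etherification of the potassium alkoxide with the primary iodide; the carbinol stereocentre is not touched.

Step 5
Reactants: 5 tributyl({[(1S)-4,4-dimethyl-2-({[tri(propan-2-yl)silyl]oxy}methyl)cyclohex-2-en-1-yl]oxy}methyl)stannane
Product: 7 [(1R)-6,6-dimethyl-2-({[tri(propan-2-yl)silyl]oxy}methyl)cyclohex-2-en-1-yl]methanol, via lithiomethyl ether 6 (not isolated)
Conditions: n-BuLi, THF, −78 → −40 °C; H2O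
Reagents that add atoms: none
Why: Still–Wittig rearrangement, in which tin–lithium exchange gives the α-alkoxymethyllithium 6 and its [2,3]-sigmatropic shift forms C5–C6 on the ring face from which the C1–O bond departs while the alkene moves to C1=C10, so the (S)-carbinol configuration is relayed suprafacially to (R)-C5.

Step 6
Reactants: 7 [(1R)-6,6-dimethyl-2-({[tri(propan-2-yl)silyl]oxy}methyl)cyclohex-2-en-1-yl]methanol
Product: 9 [(1R,2R,6R)-3,3-dimethyl-1-({[tri(propan-2-yl)silyl]oxy}methyl)bicyclo[4.1.0]heptan-2-yl]methanol, via iodomethylzinc alkoxide 8 (not isolated)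
Conditions: Et2Zn, CH2I2, CH2Cl2, 0 °C → rt; aq. NH4Cl
Reagents that add atoms: diiodomethane, ICI
Why: Et2Zn converts the C6 hydroxyl into a zinc alkoxide that carries the iodomethylzinc carbenoid (8, activated by the excess reagent), and CH2 is transferred to the C1=C10 alkene in a concerted, stereospecific butterfly transition state that forms C10–C20 and C1–C20 together. The closest known reaction type is the hydroxyl-directed Simmons–Smith (Furukawa variant) cyclopropanation of cyclic homoallylic alcohols. The cyclopropane is closed by this single [2+1] methylene addition to one alkene face, so its fusion to the six-membered ring can only be cis. The new stereocentres C10 and C1 are both set by the existing C5 centre, because the CH2O–Zn arm, held pseudoaxial by allylic strain against the C10 substituent, can reach only the alkene face on its own side. The step needs face selectivity opposite to the steric preference for attack anti to the C5 substituent; this is secured by the free C6 hydroxyl being the only good zinc ligand, since the C9 oxygen is a bulky, poorly coordinating silyl ether on a freely rotating arm that favours neither face.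

Step 7
Reactants: 9 [(1R,2R,6R)-3,3-dimethyl-1-({[tri(propan-2-yl)silyl]oxy}methyl)bicyclo[4.1.0]heptan-2-yl]methanol
Product: 10 [(1R,2R)-2,6,6-trimethyl-2-({[tri(propan-2-yl)silyl]oxy}methyl)cyclohexyl]methanol
Conditions: H2 (4 atm), PtO2, AcOH, rt
Reagents that add atoms: none
Why: Catalytic cyclopropane hydrogenolysis cleaves the least substituted and most accessible bond, C1–C20 (CH–CH2, opposite the quaternary C10), so C20 remains as the methyl on C10 with the configuration set in step 6, no bond to C10 being broken.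

Step 8
Reactants: 10 [(1R,2R)-2,6,6-trimethyl-2-({[tri(propan-2-yl)silyl]oxy}methyl)cyclohexyl]methanol
Product: 11 (1R,2R)-2,6,6-trimethyl-2-({[tri(propan-2-yl)silyl]oxy}methyl)cyclohexane-1-carbaldehyde
Conditions: Dess–Martin periodinane, CH2Cl2, rt
Reagents that add atoms: none
Why: Dess–Martin oxidation under near-neutral conditions should leave C5 intact, and the desired epimer (equatorial CHO, axial C20 methyl instead of axial CH2OTIPS) is also expected to be the thermodynamically preferred one.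

Step 9
Reactants: 11 (1R,2R)-2,6,6-trimethyl-2-({[tri(propan-2-yl)silyl]oxy}methyl)cyclohexane-1-carbaldehyde
Product: 12 (3E)-4-[(1R,2R)-2,6,6-trimethyl-2-({[tri(propan-2-yl)silyl]oxy}methyl)cyclohexyl]but-3-en-2-one
Conditions: (MeO)2P(O)CH2C(O)CH3, NaH, THF, 0 → 60 °C
Reagents that add atoms: dimethyl (2-oxopropyl)phosphonate, COP(=O)(OC)CC(C)=O
Why: Horner–Wadsworth–Emmons olefination, in which the small stabilised phosphonate anion should add to the hindered aldehyde and lose phosphate to give the E-enone (geometry is irrelevant after step 10); the weakly basic anion should not disturb C5.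

Step 10
Reactants: 12 (3E)-4-[(1R,2R)-2,6,6-trimethyl-2-({[tri(propan-2-yl)silyl]oxy}methyl)cyclohexyl]but-3-en-2-one
Product: 13 4-[(1R,2R)-2,6,6-trimethyl-2-({[tri(propan-2-yl)silyl]oxy}methyl)cyclohexyl]butan-2-one
Conditions: H2 (1 atm), 10% Pd/C, EtOAc, rt
Reagents that add atoms: none
Why: Heterogeneous hydrogenation saturates the conjugated C6=C7 bond selectively, leaving the ketone and the silyl ether; no stereocentre is formed.

Step 11
Reactants: 13 4-[(1R,2R)-2,6,6-trimethyl-2-({[tri(propan-2-yl)silyl]oxy}methyl)cyclohexyl]butan-2-one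
Product: 14 tri(propan-2-yl)({(1R,2R)-1,3,3-trimethyl-2-[2-(2-methyl-1,3-dioxolan-2-yl)ethyl]cyclohexyl}methoxy)silane
Conditions: HOCH2CH2OH, PPTS, benzene, reflux (Dean–Stark)
Reagents that add atoms: ethane-1,2-diol, OCCO
Why: Acid-catalysed ketalisation of the unhindered methyl ketone masks C8 against the organolithium of step 19, and the mild acid should leave the hindered TIPS ether.

Step 12
Reactants: 14 tri(propan-2-yl)({(1R,2R)-1,3,3-trimethyl-2-[2-(2-methyl-1,3-dioxolan-2-yl)ethyl]cyclohexyl}methoxy)silane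
Product: 15 {(1R,2R)-1,3,3-trimethyl-2-[2-(2-methyl-1,3-dioxolan-2-yl)ethyl]cyclohexyl}methanol
Conditions: Bu4NF, THF, rt → 50 °C
Reagents that add atoms: none
Why: Fluoride-mediated desilylation frees the C9 hydroxyl under basic conditions that the dioxolane tolerates.

Step 13
Reactants: 15 {(1R,2R)-1,3,3-trimethyl-2-[2-(2-methyl-1,3-dioxolan-2-yl)ethyl]cyclohexyl}methanol
Product: 16 (1R,2R)-1,3,3-trimethyl-2-[2-(2-methyl-1,3-dioxolan-2-yl)ethyl]cyclohexane-1-carbaldehyde
Conditions: Pr4N[RuO4] (5 mol%), NMO, 4 Å molecular sieves, CH2Cl2, rt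
Reagents that add atoms: none
Why: Ley–Griffith oxidation under neutral conditions preserves the ketal, and the aldehyde sits on quaternary C10 and cannot epimerise.

Step 14
Reactants: 17 3-methylglutaric anhydride
Product: 18 (3S)-5-methoxy-3-methyl-5-oxopentanoic acid
Conditions: MeOH, (DHQD)2AQN (1,4-bis(dihydroquinidin-9-O-yl)anthraquinone, cat.), Et2O, −40 °C
Reagents that add atoms: methanol, CO
Why: Cinchona-alkaloid-catalysed desymmetrising methanolysis of a prochiral cyclic anhydride, in which the chiral amine acts as a general base and selects one of the two enantiotopic carbonyls, setting the future C13 centre.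

Step 15
Reactants: 18 (3S)-5-methoxy-3-methyl-5-oxopentanoic acid
Product: 19 methyl (3S)-5-hydroxy-3-methylpentanoate
Conditions: BH3·SMe2, THF, 0 °C → rt; MeOH, then H2O
Reagents that add atoms: none
Why: Chemoselective borane reduction of the carboxylic acid (via the acyloxyborane) in the presence of the methyl ester; the stereocentre is remote and untouched.

Step 16
Reactants: 19 methyl (3S)-5-hydroxy-3-methylpentanoate
Product: 20 methyl (3S)-5-{[tert-butyl(dimethyl)silyl]oxy}-3-methylpentanoate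
Conditions: TBSCl, imidazole, CH2Cl2, rt
Reagents that add atoms: tert-butyl(chloro)dimethylsilane, CC(C)(C)[Si](C)(C)Cl
Why: Silylation of the primary alcohol, carried out directly on crude 19, forestalls lactonisation and masks the future C15 oxygen.

Step 17
Reactants: 20 methyl (3S)-5-{[tert-butyl(dimethyl)silyl]oxy}-3-methylpentanoate
Product: 21 (3R)-5-{[tert-butyl(dimethyl)silyl]oxy}-3-methylpentan-1-ol
Conditions: LiAlH4, THF, 0 °C
Reagents that add atoms: none
Why: Hydride reduction of the ester to the primary alcohol (future C11) leaves the silyl ether; the descriptor changes only through ligand priorities.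

Step 18
Reactants: 21 (3R)-5-{[tert-butyl(dimethyl)silyl]oxy}-3-methylpentan-1-ol
Product: 22 tert-butyl{[(3S)-5-iodo-3-methylpentyl]oxy}dimethylsilane
Conditions: I2, PPh3, imidazole, CH2Cl2, 0 °C → rt
Reagents that add atoms: iodine, II
Why: Appel-type iodination of an unhindered primary alcohol through the alkoxyphosphonium ion; the silyl ether and the stereocentre are unaffected.

Step 19
Reactants: 22 tert-butyl{[(3S)-5-iodo-3-methylpentyl]oxy}dimethylsilane; 16 (1R,2R)-1,3,3-trimethyl-2-[2-(2-methyl-1,3-dioxolan-2-yl)ethyl]cyclohexane-1-carbaldehyde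
Product: 24 (4R)-6-{[tert-butyl(dimethyl)silyl]oxy}-4-methyl-1-{(1R,2R)-1,3,3-trimethyl-2-[2-(2-methyl-1,3-dioxolan-2-yl)ethyl]cyclohexyl}hexan-1-ol (both C9 epimers), via alkyllithium 23 (not isolated)
Conditions: 22, t-BuLi (2 equiv per 22), Et2O/pentane, −78 °C; then 16, −78 → 0 °C; H2O
Reagents that add atoms: none
Why: Iodine–lithium exchange gives a primary alkyllithium that adds 1,2 to the non-enolisable, hindered aldehyde to form C9–C11; the C9 carbinol configuration is irrelevant because it is oxidised in step 20, and the ketal and silyl ether are inert.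

Step 20
Reactants: 24 (4R)-6-{[tert-butyl(dimethyl)silyl]oxy}-4-methyl-1-{(1R,2R)-1,3,3-trimethyl-2-[2-(2-methyl-1,3-dioxolan-2-yl)ethyl]cyclohexyl}hexan-1-ol
Product: 26 (3R)-3-methyl-6-oxo-6-[(1R,2R)-1,3,3-trimethyl-2-(3-oxobutyl)cyclohexyl]hexanoic acid, via keto diol 25 (not isolated)
Conditions: 2 M aq. HCl, acetone, rt; then CrO3/H2SO4/H2O (Jones reagent), 0 °C
Reagents that add atoms: water, O
Why: Aqueous acid hydrolyses the dioxolane and the primary silyl ether, and Jones oxidation then converts the hindered C9 carbinol into the ketone and the C15 alcohol, through the aldehyde hydrate, into the acid; none of C5, C10 or C13 is α to a carbonyl with an exchangeable hydrogen.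

Step 21
Reactants: 26 (3R)-3-methyl-6-oxo-6-[(1R,2R)-1,3,3-trimethyl-2-(3-oxobutyl)cyclohexyl]hexanoic acid; 27 (S)-solketal, [(4S)-2,2-dimethyl-1,3-dioxolan-4-yl]methanol
Product: 28 [(4R)-2,2-dimethyl-1,3-dioxolan-4-yl]methyl (3R)-3-methyl-6-oxo-6-[(1R,2R)-1,3,3-trimethyl-2-(3-oxobutyl)cyclohexyl]hexanoate
Conditions: EDC·HCl, DMAP, CH2Cl2, rt
Reagents that add atoms: none
Why: Steglich esterification of the unhindered C15 acid with the primary hydroxyl of solketal; the glycerol centre is not involved and only its descriptor changes.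

Step 22
Reactants: 28 [(4R)-2,2-dimethyl-1,3-dioxolan-4-yl]methyl (3R)-3-methyl-6-oxo-6-[(1R,2R)-1,3,3-trimethyl-2-(3-oxobutyl)cyclohexyl]hexanoate
Product: 29 (2R)-2,3-dihydroxypropyl (3R)-3-methyl-6-oxo-6-[(1R,2R)-1,3,3-trimethyl-2-(3-oxobutyl)cyclohexyl]hexanoate
Conditions: AcOH/H2O (4:1), 40 °C
Reagents that add atoms: none
Why: Mild acid hydrolysis of the acetonide breaks only the acetal C–O bonds, so the glycerol centre is retained, and the weak acid should keep acyl migration and ester cleavage negligible.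

Step 23
Reactants: 29 (2R)-2,3-dihydroxypropyl (3R)-3-methyl-6-oxo-6-[(1R,2R)-1,3,3-trimethyl-2-(3-oxobutyl)cyclohexyl]hexanoate
Product: 30 (2R)-3-(acetyloxy)-2-hydroxypropyl (3R)-3-methyl-6-oxo-6-[(1R,2R)-1,3,3-trimethyl-2-(3-oxobutyl)cyclohexyl]hexanoate (CNP0140002.1)
Conditions: AcCl (1.1 equiv), 2,4,6-collidine, CH2Cl2, −78 °C
Reagents that add atoms: acetyl chloride, CC(=O)Cl
Why: Kinetically selective acylation of the primary over the secondary hydroxyl with a hindered pyridine base at low temperature gives the 1,3-diacylglycerol, which is also the more stable regioisomer.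

Compound list
1 | 4,4-dimethylcyclohex-2-en-1-one | CC1(C)CCC(=O)C=C1 | starting material
2 | 2-(hydroxymethyl)-4,4-dimethylcyclohex-2-en-1-one | O=C1CCC(C)(C)C=C1CO | intermediate
3 | 4,4-dimethyl-2-({[tri(propan-2-yl)silyl]oxy}methyl)cyclohex-2-en-1-one | O=C1CCC(C)(C)C=C1CO[Si](C(C)C)(C(C)C)C(C)C | intermediate
4 | (1S)-4,4-dimethyl-2-({[tri(propan-2-yl)silyl]oxy}methyl)cyclohex-2-en-1-ol | O[C@H]1CCC(C)(C)C=C1CO[Si](C(C)C)(C(C)C)C(C)C | intermediate
5 | tributyl({[(1S)-4,4-dimethyl-2-({[tri(propan-2-yl)silyl]oxy}methyl)cyclohex-2-en-1-yl]oxy}methyl)stannane | CCCC[Sn](CCCC)(CCCC)CO[C@H]1CCC(C)(C)C=C1CO[Si](C(C)C)(C(C)C)C(C)C | intermediate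
6 | lithiomethyl ether of 4 (α-alkoxymethyllithium, not isolated) | [Li]CO[C@H]1CCC(C)(C)C=C1CO[Si](C(C)C)(C(C)C)C(C)C | intermediate
7 | [(1R)-6,6-dimethyl-2-({[tri(propan-2-yl)silyl]oxy}methyl)cyclohex-2-en-1-yl]methanol (key-step precursor) | OC[C@@H]1C(C)(C)CCC=C1CO[Si](C(C)C)(C(C)C)C(C)C | intermediate
8 | iodomethylzinc alkoxide of 7 (not isolated) | IC[Zn]OC[C@@H]1C(C)(C)CCC=C1CO[Si](C(C)C)(C(C)C)C(C)C | intermediate
9 | [(1R,2R,6R)-3,3-dimethyl-1-({[tri(propan-2-yl)silyl]oxy}methyl)bicyclo[4.1.0]heptan-2-yl]methanol (cyclopropane CH2 cis to CH2OH; key-step product) | OC[C@@H]1C(C)(C)CC[C@@H]2C[C@]12CO[Si](C(C)C)(C(C)C)C(C)C | intermediate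
10 | [(1R,2R)-2,6,6-trimethyl-2-({[tri(propan-2-yl)silyl]oxy}methyl)cyclohexyl]methanol (2-methyl cis to CH2OH) | OC[C@@H]1C(C)(C)CCC[C@@]1(C)CO[Si](C(C)C)(C(C)C)C(C)C | intermediate
11 | (1R,2R)-2,6,6-trimethyl-2-({[tri(propan-2-yl)silyl]oxy}methyl)cyclohexane-1-carbaldehyde | O=C[C@@H]1C(C)(C)CCC[C@@]1(C)CO[Si](C(C)C)(C(C)C)C(C)C | intermediate
12 | (3E)-4-[(1R,2R)-2,6,6-trimethyl-2-({[tri(propan-2-yl)silyl]oxy}methyl)cyclohexyl]but-3-en-2-one | CC(=O)/C=C/[C@@H]1C(C)(C)CCC[C@@]1(C)CO[Si](C(C)C)(C(C)C)C(C)C | intermediate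
13 | 4-[(1R,2R)-2,6,6-trimethyl-2-({[tri(propan-2-yl)silyl]oxy}methyl)cyclohexyl]butan-2-one | CC(=O)CC[C@@H]1C(C)(C)CCC[C@@]1(C)CO[Si](C(C)C)(C(C)C)C(C)C | intermediate
14 | tri(propan-2-yl)({(1R,2R)-1,3,3-trimethyl-2-[2-(2-methyl-1,3-dioxolan-2-yl)ethyl]cyclohexyl}methoxy)silane | CC1(CC[C@@H]2C(C)(C)CCC[C@@]2(C)CO[Si](C(C)C)(C(C)C)C(C)C)OCCO1 | intermediate
15 | {(1R,2R)-1,3,3-trimethyl-2-[2-(2-methyl-1,3-dioxolan-2-yl)ethyl]cyclohexyl}methanol | CC1(CC[C@@H]2C(C)(C)CCC[C@@]2(C)CO)OCCO1 | intermediate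
16 | (1R,2R)-1,3,3-trimethyl-2-[2-(2-methyl-1,3-dioxolan-2-yl)ethyl]cyclohexane-1-carbaldehyde | CC1(CC[C@@H]2C(C)(C)CCC[C@@]2(C)C=O)OCCO1 | intermediate
17 | 3-methylglutaric anhydride (4-methyloxane-2,6-dione) | CC1CC(=O)OC(=O)C1 | starting material
18 | (3S)-5-methoxy-3-methyl-5-oxopentanoic acid | COC(=O)C[C@@H](C)CC(=O)O | intermediate
19 | methyl (3S)-5-hydroxy-3-methylpentanoate | COC(=O)C[C@@H](C)CCO | intermediate
20 | methyl (3S)-5-{[tert-butyl(dimethyl)silyl]oxy}-3-methylpentanoate | COC(=O)C[C@@H](C)CCO[Si](C)(C)C(C)(C)C | intermediate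
21 | (3R)-5-{[tert-butyl(dimethyl)silyl]oxy}-3-methylpentan-1-ol | OCC[C@@H](C)CCO[Si](C)(C)C(C)(C)C | intermediate
22 | tert-butyl{[(3S)-5-iodo-3-methylpentyl]oxy}dimethylsilane | ICC[C@@H](C)CCO[Si](C)(C)C(C)(C)C | intermediate
23 | (3R)-5-{[tert-butyl(dimethyl)silyl]oxy}-3-methylpentyllithium (not isolated) | [Li]CC[C@@H](C)CCO[Si](C)(C)C(C)(C)C | intermediate
24 | (4R)-6-{[tert-butyl(dimethyl)silyl]oxy}-4-methyl-1-{(1R,2R)-1,3,3-trimethyl-2-[2-(2-methyl-1,3-dioxolan-2-yl)ethyl]cyclohexyl}hexan-1-ol (both C9 epimers) | CC1(CC[C@@H]2C(C)(C)CCC[C@@]2(C)C(O)CC[C@@H](C)CCO[Si](C)(C)C(C)(C)C)OCCO1 | intermediate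
25 | 4-{(1R,2R)-2-[(4R)-1,6-dihydroxy-4-methylhexyl]-2,6,6-trimethylcyclohexyl}butan-2-one (keto diol, not isolated) | CC(=O)CC[C@@H]1C(C)(C)CCC[C@@]1(C)C(O)CC[C@@H](C)CCO | intermediate
26 | (3R)-3-methyl-6-oxo-6-[(1R,2R)-1,3,3-trimethyl-2-(3-oxobutyl)cyclohexyl]hexanoic acid | CC(=O)CC[C@@H]1C(C)(C)CCC[C@@]1(C)C(=O)CC[C@@H](C)CC(=O)O | intermediate
27 | (S)-solketal, [(4S)-2,2-dimethyl-1,3-dioxolan-4-yl]methanol | OC[C@H]1COC(C)(C)O1 | starting material
28 | [(4R)-2,2-dimethyl-1,3-dioxolan-4-yl]methyl (3R)-3-methyl-6-oxo-6-[(1R,2R)-1,3,3-trimethyl-2-(3-oxobutyl)cyclohexyl]hexanoate | CC(=O)CC[C@@H]1C(C)(C)CCC[C@@]1(C)C(=O)CC[C@@H](C)CC(=O)OC[C@H]2COC(C)(C)O2 | intermediate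
29 | (2R)-2,3-dihydroxypropyl (3R)-3-methyl-6-oxo-6-[(1R,2R)-1,3,3-trimethyl-2-(3-oxobutyl)cyclohexyl]hexanoate | CC(=O)CC[C@@H]1C(C)(C)CCC[C@@]1(C)C(=O)CC[C@@H](C)CC(=O)OC[C@H](O)CO | intermediate
30 | (2R)-3-(acetyloxy)-2-hydroxypropyl (3R)-3-methyl-6-oxo-6-[(1R,2R)-1,3,3-trimethyl-2-(3-oxobutyl)cyclohexyl]hexanoate (CNP0140002.1) | CC(=O)CC[C@@H]1C(C)(C)CCC[C@@]1(C)C(=O)CC[C@@H](C)CC(=O)OC[C@H](O)COC(C)=O | target

Total step count: 23 (18 on the main line, 5 for the side-chain iodide 22).
Longest linear sequence: 18 steps (steps 1–13 and 19–23, from 1 to 30).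

Steps most likely to fail

Step 5. The [2,3] shift must form a C–C bond at C5 next to the quaternary C4, so a competing [1,2] shift or simple protonation of the carbanion could divert material. The fallback sets out from 4 and returns at 7. Heating 4 with N,N-dimethylformamide dimethyl acetal (xylene, 150 °C) generates the allyloxy(dimethylamino)carbene. Its suprafacial [2,3]-sigmatropic rearrangement places the amide carbon on C5 on the same face and should give (1R)-N,N,6,6-tetramethyl-2-({[tri(propan-2-yl)silyl]oxy}methyl)cyclohex-2-ene-1-carboxamide F1. Reduction of the tertiary amide with LiEt3BH (THF, 0 °C) would then give 7.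

Step 6. Facial selectivity could be poor if the homoallylic zinc alkoxide holds the carbenoid too loosely, and methylene transfer to the hindered trisubstituted alkene could be slow. The fallback sets out from 7 and returns at 9, replacing substrate control by reagent control through the allylic oxygen.
- The C6 hydroxyl is acetylated (Ac2O, pyridine, DMAP) to [(1R)-6,6-dimethyl-2-({[tri(propan-2-yl)silyl]oxy}methyl)cyclohex-2-en-1-yl]methyl acetate F2.
- The silyl ether is cleaved with HF·pyridine to the allylic alcohol [(1R)-2-(hydroxymethyl)-6,6-dimethylcyclohex-2-en-1-yl]methyl acetate F3.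
- F3 is cyclopropanated with Zn(CH2I)2·DME and the stoichiometric chiral ligand 2-butyl-N,N,N′,N′-tetramethyl-1,3,2-dioxaborolane-4,5-dicarboxamide. The ligand enantiomer is chosen by the established model for attack on the face syn to C6 and must be confirmed on the first run. This should give [(1R,2R,6R)-1-(hydroxymethyl)-3,3-dimethylbicyclo[4.1.0]heptan-2-yl]methyl acetate F4.
- Silylation (TIPSOTf, 2,6-lutidine) gives [(1R,2R,6R)-3,3-dimethyl-1-({[tri(propan-2-yl)silyl]oxy}methyl)bicyclo[4.1.0]heptan-2-yl]methyl acetate F5, and methanolysis of the acetate (K2CO3, MeOH) returns 9.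

Step 9. Olefination of the doubly neopentyl aldehyde could be slow, with base-mediated epimerisation at C5 as the competing process. The fallback sets out from 11 and returns at 12. The small lithium enolate of acetone (LDA, acetone, THF, −78 °C) adds to 11 to give the aldol 4-hydroxy-4-[(1R,2R)-2,6,6-trimethyl-2-({[tri(propan-2-yl)silyl]oxy}methyl)cyclohexyl]butan-2-one F6. Acid-catalysed dehydration (TsOH, benzene, reflux) then gives enone 12.

Further compounds
F1 | step 5 | (1R)-N,N,6,6-tetramethyl-2-({[tri(propan-2-yl)silyl]oxy}methyl)cyclohex-2-ene-1-carboxamide | CN(C)C(=O)[C@@H]1C(C)(C)CCC=C1CO[Si](C(C)C)(C(C)C)C(C)C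
F2 | step 6 | [(1R)-6,6-dimethyl-2-({[tri(propan-2-yl)silyl]oxy}methyl)cyclohex-2-en-1-yl]methyl acetate | CC(=O)OC[C@@H]1C(C)(C)CCC=C1CO[Si](C(C)C)(C(C)C)C(C)C
F3 | step 6 | [(1R)-2-(hydroxymethyl)-6,6-dimethylcyclohex-2-en-1-yl]methyl acetate | CC(=O)OC[C@@H]1C(C)(C)CCC=C1CO
F4 | step 6 | [(1R,2R,6R)-1-(hydroxymethyl)-3,3-dimethylbicyclo[4.1.0]heptan-2-yl]methyl acetate | CC(=O)OC[C@@H]1C(C)(C)CC[C@@H]2C[C@]12CO
F5 | step 6 | [(1R,2R,6R)-3,3-dimethyl-1-({[tri(propan-2-yl)silyl]oxy}methyl)bicyclo[4.1.0]heptan-2-yl]methyl acetate | CC(=O)OC[C@@H]1C(C)(C)CC[C@@H]2C[C@]12CO[Si](C(C)C)(C(C)C)C(C)C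
F6 | step 9 | 4-hydroxy-4-[(1R,2R)-2,6,6-trimethyl-2-({[tri(propan-2-yl)silyl]oxy}methyl)cyclohexyl]butan-2-one | CC(=O)CC(O)[C@@H]1C(C)(C)CCC[C@@]1(C)CO[Si](C(C)C)(C(C)C)C(C)C
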